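## Structural features

The target 12 is a 1,3,5-trisubstituted benzene, a 5-alkylresorcinol mono-methyl ether whose ring carries one free phenol, one methyl ether and an unbranched C17 chain attached through its benzylic carbon (chain numbering throughout: C1 benzylic CH2, C2 carbinol carbon, C3–C17 the tail). The only stereocentre is C2, a secondary carbinol of R configuration with no stereogenic neighbour, so its configuration must come from a reagent or a catalyst. C2 is flanked by two methylene groups of similar size, the benzylic C1 and C3 of the pentadecyl tail, so methods that read a steric difference between the two flanks (ketone reduction, for instance) are poorly suited, and this is the real difficulty. The two ring oxygens differ only as OH and OCH3 and sit meta to each other, a distinction that is bought with commercial 3-hydroxy-5-methoxybenzaldehyde. The target itself is robust apart from its electron-rich phenol ring, whereas the fragile points lie in the intermediates: an enolisable arylacetaldehyde and a moisture-sensitive 1-bromoalkyl ester that can lose HBr toward a conjugated enol ester. The key step exploits the fact that C2 bears oxygen: as an acyloxy-substituted carbon it supports a planar radical, and the C2–C3 bond joins it to a tail with no functional group, which a simple alkylzinc reagent can supply. The phenol is carried as a benzoate and not as a benzyl ether, which makes the ring less nucleophilic in the Lewis-acid step and lets both oxygen functions be released in one final operation.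

## Logic of the disconnections

12 ⇒ 11. The two O–acyl bonds are cut last: both hydroxyl groups of 12 are traced back to the benzoate esters of 11. The carbinol ester is what the key step leaves behind, and the phenol receives the same acyl group so that one transesterification frees both. The gain is that no separate protecting-group step stands between the key step and 12. The demand is a base that cleaves a secondary benzoate completely and acts only at the acyl carbon, so that the C2–O bond and the R configuration are untouched.

11 ⇒ 8 + 10. The C2–C3 bond is cut. It is the one place where the carbinol carbon can be parted from a piece with no functional group, and it turns a 38-carbon chiral diester into a racemic electrophile and an achiral organometallic. The demand is heavy: the forward step must create C2 with R configuration from racemic 8, leave two esters alone, and avoid elimination toward the conjugated enol ester.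

10 ⇒ 9. The C–Zn bond is cut, because the nucleophile is then traced to a commercial primary bromide in a single operation. The demand is clean metal insertion without Wurtz-type homocoupling and a solution of known titre.

8 ⇒ 6 + 7. The C2–Br and C2–O bonds are cut together, because both arise when 7 adds across the carbonyl group of 6. One operation installs the leaving group and the coordinating ester. The demand is a Lewis acid mild enough not to enolise 6 or attack the ring. This is why the phenol oxygen of 6 is acylated and not alkylated: a ring with two ether oxygens would be a strong nucleophile toward the acylium and acyloxycarbenium ions of this step, and a benzylic ether could be cleaved by them.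

6 ⇒ 5. This is a functional-group interchange: the aldehyde is traced to its methyl enol ether, and no skeletal bond is cut. The gain is a storable precursor of an aldehyde that does not keep. The demand is an acid that hydrolyses a styryl ether yet spares the aryl ester.

5 ⇒ 4. The aryl O–acyl bond is cut. Placing the acylation after the olefination keeps the base-sensitive aryl ester away from the ylide and from alkoxide.

4 ⇒ 1 + 2. The C1=C2 double bond is cut (carbonyl olefination through 3). This shortens the side chain by one carbon and reaches an aldehyde in which the two meta oxygens are already distinct. The demand is enough base to carry the free phenol as its phenoxide; the alkene geometry is of no consequence.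

## Other disconnections considered

Alternative 1: The cut lies inside the arene. The ring bond between the alkyl-bearing carbon and its ester-bearing neighbour is opened, which unfolds the benzene ring into the open-chain triketo ester methyl (R)-9-(tert-butyldimethylsilyloxy)-3,5,7-trioxotetracosanoate A2. In the forward step mild base would enolise A2 at its C2, the enolate would add to the C7 ketone in a six-membered aldol closure, and loss of water with enolisation would give the resorcylate methyl (R)-6-[2-(tert-butyldimethylsilyloxy)heptadecyl]-2,4-dihydroxybenzoate A1.
- In its favour: the ester of A1 makes the two phenols unlike (one hydrogen-bonded to the carbonyl, one free), so mono-O-methylation should be selective. The stereocentre would be made beforehand by a very dependable method such as Noyori hydrogenation of a β-keto ester. On certainty of the C2 configuration this plan is the better of the two.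
- Against it here: the silyloxy group of A2 sits β to the C7 ketone, so the base that triggers the aldol can also expel silanolate by an E1cB path. Poly-β-carbonyl chains such as A2 can also close to pyrones. After A1, O-methylation, ester hydrolysis, decarboxylation and desilylation remain, and the ester that differentiated the phenols is discarded.
- Comparison: structurally it builds a ring that 1 supplies ready-made with the oxygen pattern already differentiated, so its built-in phenol differentiation is only the equal of the chosen plan. Mechanistically it is ionic and free of transition metals, which is an equal or slightly better position for scale-up, but the selectivity problem moves from enantiocontrol to chemoselectivity within a polyketone. In step economy it is clearly worse: four or five steps to A2 and four after A1, against seven in all.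

Alternative 2: The cut is the C1–C2 bond, with the benzyl group as a migrating group on boron and C2 as a lithiated carbamate carbon. In the forward step hexadecyl N,N-diisopropylcarbamate A4 would be deprotonated next to oxygen by a secondary alkyllithium in the presence of a chiral diamine. The configurationally stable carbenoid derived from A4 would add to boron of 2-[3-methoxy-5-(triisopropylsilyloxy)benzyl]-4,4,5,5-tetramethyl-1,3,2-dioxaborolane A5. 1,2-Migration of the benzyl group with loss of carbamate would give (R)-2-[1-(3-methoxy-5-(triisopropylsilyloxy)phenyl)heptadecan-2-yl]-4,4,5,5-tetramethyl-1,3,2-dioxaborolane A3. Oxidation of the C–B bond of A3 with retention, followed by desilylation, would finish the synthesis.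
- In its favour: the configuration is set by discrimination of the two enantiotopic protons next to oxygen in A4, not by telling the two methylene flanks of C2 apart. Long-chain primary carbamates of the kind of A4 are standard substrates, and both senses of induction are available. On predictability of the C2 configuration it is at least the equal of the chosen plan and probably the better.
- Against it here: it needs a stoichiometric chiral diamine and an alkyllithium at –78 °C. A5 needs about four steps from 1 (silylation, reduction, halide formation, borylation). After the key step the boron of A3 must be oxidised and the silyl group removed.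
- Comparison: structurally the two plans are equally convergent (two fragments, one new C–C bond, one new stereocentre). Mechanistically this is a polar two-electron 1,2-metallate shift with stoichiometric chirality, against a radical, catalytic, enantioconvergent coupling at 0 °C. Step economy is slightly worse, about eight steps against seven.

Alternative 3: The cut removes two ring bonds and takes the arene apart into (R)-3-[2-(tert-butyldimethylsilyloxy)heptadecyl]cyclobut-2-en-1-one A7 and methoxyacetylene A8. In the forward step heating would open A7 by four-electron electrocyclic ring opening to a vinylketene. Regioselective [2+2] cycloaddition with A8, a second ring opening to a dienylketene, six-electron electrocyclisation and tautomerisation would give (R)-3-[2-(tert-butyldimethylsilyloxy)heptadecyl]-5-methoxyphenol A6. Desilylation of A6 would then give 12.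
- In its favour: the ketene oxygen becomes the free phenol and the alkyne oxygen the methyl ether, meta to each other by mechanism, so no ring protecting group is needed. On this point it is the equal of the chosen plan, which gets the same from 1. The stereocentre would be set earlier from an enantiopure epoxide, which is more secure than the chosen key step. Only one step follows A6, which is better than or equal to the chosen plan.
- Against it here: A8 is volatile, thermally unstable and hazardous, and must be prepared and used fresh. A7 needs a ketene cycloaddition to a homopropargylic silyl ether and a reductive dehalogenation, after the alkyne itself has been made from the epoxide. The cascade needs prolonged heating.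
- Comparison: structurally it builds a ring that can be bought. Mechanistically it is a thermal pericyclic cascade with no catalyst and no enantiocontrol problem in the key step, but its regiochemistry rests on the polarisation of the alkoxyalkyne A8. In step economy it is about eight steps, with greater hazard, against seven.

Key step: step 6

Assumption (remark on the chemistry): the sense of induction of the nickel–bis(oxazoline) catalyst with this β-aryl electrophile is taken to follow that of simple 1-bromoalkyl benzoates. L* denotes the ligand enantiomer that delivers R at C2; both antipodes are equally accessible.

## Route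

Step 1
Reactants: 1 3-hydroxy-5-methoxybenzaldehyde; 2 (methoxymethyl)triphenylphosphonium chloride
Product: 4 3-methoxy-5-(2-methoxyethenyl)phenol (E/Z mixture), via (methoxymethylidene)triphenylphosphorane 3 (not isolated)
Conditions: 2 (1.4 equiv), KOtBu (2.5 equiv), THF, 0 °C; then 1, 0 °C to rt; aq. NH4Cl
Reagents that add atoms: (methoxymethyl)triphenylphosphonium chloride 2, [Cl-].COC[P+](c1ccccc1)(c1ccccc1)c1ccccc1
Why: Wittig methoxymethylenation; the extra equivalent of base carries the phenol as its potassium phenoxide, which is meta to the formyl group, not conjugated with it, and so should leave the aldehyde electrophilic. The E/Z ratio does not matter because both isomers hydrolyse to the same aldehyde.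

Step 2
Reactants: 4 3-methoxy-5-(2-methoxyethenyl)phenol (E/Z mixture)
Product: 5 3-methoxy-5-(2-methoxyethenyl)phenyl benzoate (E/Z mixture)
Conditions: BzCl (1.2 equiv), Et3N (1.5 equiv), DMAP (5 mol%), CH2Cl2, 0 °C to rt
Reagents that add atoms: benzoyl chloride, O=C(Cl)c1ccccc1
Why: O-acylation of a phenol under nucleophilic catalysis; the basic medium keeps the acid-labile enol ether intact. Doing it after the olefination means the aryl ester never meets the ylide or alkoxide.

Step 3
Reactants: 5 3-methoxy-5-(2-methoxyethenyl)phenyl benzoate (E/Z mixture)
Product: 6 3-methoxy-5-(2-oxoethyl)phenyl benzoate
Conditions: HCO2H/H2O (9:1), CH2Cl2, rt; cold aq. NaHCO3 wash; used crude at once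
Reagents that add atoms: water, O
Why: Acid-catalysed enol ether hydrolysis: protonation at the benzylic carbon, hydration of the oxocarbenium ion and loss of methanol. The aryl benzoate and aryl methyl ether should be stable to aqueous formic acid at rt, and the aldehyde is taken on without storage because arylacetaldehydes self-condense.

Step 4
Reactants: 6 3-methoxy-5-(2-oxoethyl)phenyl benzoate; 7 benzoyl bromide
Product: 8 racemic 2-[3-(benzoyloxy)-5-methoxyphenyl]-1-bromoethyl benzoate
Conditions: 7 (1.05 equiv), ZnBr2 (5 mol%), CH2Cl2, –20 to 0 °C; filtration through Celite under argon, evaporation; used at once
Reagents that add atoms: benzoyl bromide 7, O=C(Br)c1ccccc1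
Why: Lewis-acid-catalysed addition of an acyl bromide across an aldehyde carbonyl: O-acylation gives an acyloxycarbenium ion that bromide captures, and the new C2 centre is racemic by design. The ring carries a benzoate and one methyl ether in place of two ether groups, which should hold back Friedel–Crafts attack by the cationic intermediates.

Step 5
Reactants: 9 1-bromopentadecane
Product: 10 pentadecylzinc bromide (DMA solution)
Conditions: Zn dust (1.5 equiv), I2 (5 mol%), DMA, 70 °C; titration with I2
Reagents that add atoms: zinc, [Zn]
Why: Direct insertion of iodine-activated zinc into a primary alkyl bromide in a polar amide solvent. The unfunctionalised chain offers no competing site, and the solution is used as prepared.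

Step 6
Reactants: 8 racemic 2-[3-(benzoyloxy)-5-methoxyphenyl]-1-bromoethyl benzoate; 10 pentadecylzinc bromide
Product: 11 (R)-1-[3-(benzoyloxy)-5-methoxyphenyl]heptadecan-2-yl benzoate
Conditions: 10 (1.5 equiv), NiBr2·glyme (10 mol%), chiral bis(oxazoline) L* (12 mol%), THF/DMA, 0 °C
Reagents that add atoms: pentadecylzinc bromide 10, CCCCCCCCCCCCCCC[Zn]Br
Why: This is a nickel-catalysed enantioconvergent Negishi-type alkyl–alkyl coupling of a racemic 1-bromoalkyl ester with a primary alkylzinc halide, a known reaction type applied here to a member that carries a β-aryl group. A monovalent nickel–bis(oxazoline) species abstracts bromine from either enantiomer of 8 and releases the same planar, oxygen-stabilised α-benzoyloxy radical, so the configuration of the C–Br carbon is erased. Transmetalation from 10 gives a ligated pentadecylnickel bromide (divalent nickel) that captures the radical, and reductive elimination from the resulting trivalent dialkylnickel forms the C2–C3 bond and returns monovalent nickel to the chain. No ring is closed. The one new stereocentre, C2, is set under catalyst control: the benzoate carbonyl binds nickel, so the C2-symmetric ligand has to tell an oxygen substituent from two carbon substituents and not the benzylic CH2 from the chain CH2, and the ligand enantiomer that gives R is used. The step needs chemoselectivity for the C–Br bond over the two ester groups, which the weak C–Br bond next to oxygen and the inertness of alkylzinc halides and of this catalyst toward aryl and alkyl benzoates at 0 °C should secure. It also needs radical capture to outrun loss of HBr and β-hydride elimination toward the conjugated enol benzoate; the low temperature, the excess of 10 and the benzoate-bearing ring, which gives no push toward a benzylic cation, are the safeguards.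

Step 7
Reactants: 11 (R)-1-[3-(benzoyloxy)-5-methoxyphenyl]heptadecan-2-yl benzoate
Product: 12 (R)-1-(3-hydroxy-5-methoxyphenyl)heptadecan-2-ol
Conditions: K2CO3 (3 equiv), MeOH/THF (3:1), 40 °C; aq. NH4Cl
Reagents that add atoms: none
Why: Base-mediated transesterification (methanolysis) of both benzoates, the aryl ester quickly and the secondary alkyl ester more slowly. Attack is at the acyl carbon, so the C2–O bond is never broken and the R configuration is retained.

## Compound list

1 | 3-hydroxy-5-methoxybenzaldehyde | COc1cc(O)cc(C=O)c1 | starting material
2 | (methoxymethyl)triphenylphosphonium chloride | [Cl-].COC[P+](c1ccccc1)(c1ccccc1)c1ccccc1 | starting material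
3 | (methoxymethylidene)triphenylphosphorane | COC=P(c1ccccc1)(c1ccccc1)c1ccccc1 | intermediate
4 | 3-methoxy-5-(2-methoxyethenyl)phenol, E/Z mixture | COC=Cc1cc(O)cc(OC)c1 | intermediate
5 | 3-methoxy-5-(2-methoxyethenyl)phenyl benzoate, E/Z mixture | COC=Cc1cc(OC)cc(OC(=O)c2ccccc2)c1 | intermediate
6 | 3-methoxy-5-(2-oxoethyl)phenyl benzoate | COc1cc(CC=O)cc(OC(=O)c2ccccc2)c1 | intermediate
7 | benzoyl bromide | O=C(Br)c1ccccc1 | starting material
8 | racemic 2-[3-(benzoyloxy)-5-methoxyphenyl]-1-bromoethyl benzoate | COc1cc(CC(Br)OC(=O)c2ccccc2)cc(OC(=O)c2ccccc2)c1 | intermediate
9 | 1-bromopentadecane | CCCCCCCCCCCCCCCBr | starting material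
10 | pentadecylzinc bromide | CCCCCCCCCCCCCCC[Zn]Br | intermediate
11 | (R)-1-[3-(benzoyloxy)-5-methoxyphenyl]heptadecan-2-yl benzoate | CCCCCCCCCCCCCCC[C@@H](OC(=O)c1ccccc1)Cc1cc(OC)cc(OC(=O)c2ccccc2)c1 | intermediate
12 | (R)-1-(3-hydroxy-5-methoxyphenyl)heptadecan-2-ol | CCCCCCCCCCCCCCC[C@@H](O)Cc1cc(O)cc(OC)c1 | target

## Step count and least certain steps

Total step count: 7. Longest linear sequence: 6 steps (1, 2, 3, 4, 6, 7). Step 5 is a one-step side branch that feeds step 6.

Step 6 (key step).
- What may go wrong: loss of HBr from 8, or β-hydride elimination at the alkylnickel stage, toward the conjugated enol benzoate may compete with radical capture. Enantioselection may also be eroded, because the β-aryl group changes the shape the catalyst reads compared with purely aliphatic electrophiles.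
- Fallback: it sets out from 6 and returns at 12, setting C2 by reagent-controlled allylboration and building the tail afterwards. Addition of the enantiomer of B-allyldiisopinocampheylborane that gives the R carbinol to 6 (Et2O, –78 °C; ethanolamine work-up instead of alkaline peroxide, to spare the aryl ester) should give 3-[(2R)-2-hydroxypent-4-en-1-yl]-5-methoxyphenyl benzoate F1. Cross-metathesis of F1 with 1-tetradecene (second-generation Grubbs catalyst, CH2Cl2, 40 °C) should give 3-[(2R)-2-hydroxyheptadec-4-en-1-yl]-5-methoxyphenyl benzoate F2. Hydrogenation (H2, Pd/C, EtOAc) should give 3-[(2R)-2-hydroxyheptadecyl]-5-methoxyphenyl benzoate F3. Methanolysis under the conditions of step 7 then gives 12.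

Step 4.
- What may go wrong: enolisation of the arylacetaldehyde under the Lewis acid, leading to self-condensation, and hydrolysis or loss of HBr from the bromo ester during handling.
- Fallback: it sets out from 6 and returns at 8, making the elimination product on purpose and adding HBr back. O-Benzoylation of the enol form of 6 (BzCl, Et3N, DMAP, CH2Cl2) should give 2-[3-(benzoyloxy)-5-methoxyphenyl]ethenyl benzoate F4. Anhydrous HBr in CH2Cl2 at –20 °C should then add in the Markovnikov sense, the proton going to the benzylic carbon and bromide to the acyloxy-stabilised cation as in the hydrohalogenation of vinyl esters, to give 8.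

Step 3.
- What may go wrong: slow hydrolysis of the conjugated enol ether, which would call for stronger acid and so invite self-condensation of the aldehyde as it forms, or partial loss of the aryl ester.
- Fallback: it sets out from 1 and returns at 6, reaching the aldehyde by oxidation of a primary alcohol under neutral conditions. Methylenation of 1 (Ph3PCH3Br, KOtBu in excess, THF) should give 3-ethenyl-5-methoxyphenol F5. Hydroboration–oxidation (9-BBN in excess, THF; then NaOH, H2O2) should give 3-(2-hydroxyethyl)-5-methoxyphenol F6. Selective acylation of the phenoxide under Schotten–Baumann conditions (BzCl, aq. NaOH, CH2Cl2, 0 °C) should give 3-(2-hydroxyethyl)-5-methoxyphenyl benzoate F7. Dess–Martin oxidation (NaHCO3, CH2Cl2) then gives 6.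

Step 1.
- What may go wrong: incomplete olefination if the potassium phenoxide of 1 precipitates from THF or if proton exchange drains the ylide.
- Fallback: it sets out from 1 and returns at 5, reversing the order of protection and olefination. Benzoylation of 1 (BzCl, Et3N, DMAP, CH2Cl2) should give 3-formyl-5-methoxyphenyl benzoate F8. Ylide 3 is then generated from 2 with a slight deficit of NaN(SiMe3)2 (no alkoxide present) and added to F8 at –78 °C, where the aldehyde should be consumed well before the aryl ester is attacked, to give 5.

## Further compounds

F1 | step 6 | 3-[(2R)-2-hydroxypent-4-en-1-yl]-5-methoxyphenyl benzoate | C=CC[C@@H](O)Cc1cc(OC)cc(OC(=O)c2ccccc2)c1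
F2 | step 6 | 3-[(2R)-2-hydroxyheptadec-4-en-1-yl]-5-methoxyphenyl benzoate (E/Z mixture) | CCCCCCCCCCCCC=CC[C@@H](O)Cc1cc(OC)cc(OC(=O)c2ccccc2)c1
F3 | step 6 | 3-[(2R)-2-hydroxyheptadecyl]-5-methoxyphenyl benzoate | CCCCCCCCCCCCCCC[C@@H](O)Cc1cc(OC)cc(OC(=O)c2ccccc2)c1
F4 | step 4 | 2-[3-(benzoyloxy)-5-methoxyphenyl]ethenyl benzoate (E/Z mixture) | COc1cc(C=COC(=O)c2ccccc2)cc(OC(=O)c2ccccc2)c1
F5 | step 3 | 3-ethenyl-5-methoxyphenol | C=Cc1cc(O)cc(OC)c1
F6 | step 3 | 3-(2-hydroxyethyl)-5-methoxyphenol | OCCc1cc(O)cc(OC)c1
F7 | step 3 | 3-(2-hydroxyethyl)-5-methoxyphenyl benzoate | OCCc1cc(OC)cc(OC(=O)c2ccccc2)c1
F8 | step 1 | 3-formyl-5-methoxyphenyl benzoate | COc1cc(C=O)cc(OC(=O)c2ccccc2)c1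
A1 | alternative 1 | methyl (R)-6-[2-(tert-butyldimethylsilyloxy)heptadecyl]-2,4-dihydroxybenzoate | CCCCCCCCCCCCCCC[C@@H](O[Si](C)(C)C(C)(C)C)Cc1cc(O)cc(O)c1C(=O)OC
A2 | alternative 1 | methyl (R)-9-(tert-butyldimethylsilyloxy)-3,5,7-trioxotetracosanoate | CCCCCCCCCCCCCCC[C@@H](O[Si](C)(C)C(C)(C)C)CC(=O)CC(=O)CC(=O)CC(=O)OC
A3 | alternative 2 | (R)-2-[1-(3-methoxy-5-(triisopropylsilyloxy)phenyl)heptadecan-2-yl]-4,4,5,5-tetramethyl-1,3,2-dioxaborolane | CCCCCCCCCCCCCCC[C@@H](B1OC(C)(C)C(C)(C)O1)Cc1cc(O[Si](C(C)C)(C(C)C)C(C)C)cc(OC)c1
A4 | alternative 2 | hexadecyl N,N-diisopropylcarbamate | CCCCCCCCCCCCCCCCOC(=O)N(C(C)C)C(C)C
A5 | alternative 2 | 2-[3-methoxy-5-(triisopropylsilyloxy)benzyl]-4,4,5,5-tetramethyl-1,3,2-dioxaborolane | COc1cc(CB2OC(C)(C)C(C)(C)O2)cc(O[Si](C(C)C)(C(C)C)C(C)C)c1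
A6 | alternative 3 | (R)-3-[2-(tert-butyldimethylsilyloxy)heptadecyl]-5-methoxyphenol | CCCCCCCCCCCCCCC[C@@H](O[Si](C)(C)C(C)(C)C)Cc1cc(O)cc(OC)c1
A7 | alternative 3 | (R)-3-[2-(tert-butyldimethylsilyloxy)heptadecyl]cyclobut-2-en-1-one | CCCCCCCCCCCCCCC[C@@H](O[Si](C)(C)C(C)(C)C)CC1=CC(=O)C1
A8 | alternative 3 | methoxyacetylene | COC#C
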